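**Retrosynthetic overview**
1. Platanetin 8 ⇒ hydroquinone 7-O-prenyl ether 5. The C6–prenyl bond comes from an O-to-C relay: a new palladium-catalysed allylic C–O transposition to the tert-prenyl ether, then Claisen rearrangement. C6 is the only open ortho carbon.
2. 5 ⇒ galangin 7-O-prenyl ether 3. The key C8–O bond is made by para-selective C–H oxygenation of the 5-phenol (Elbs). This completes the oxygen pattern and blocks C8.
3. 3 ⇒ galangin 1 + prenyl bromide 2. The O7–C bond is made by selective etherification; the ether masks O7 during the oxidation and carries the five carbons.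
4. No ring is formed: rings A, C and B come intact from commercial galangin.

Assumption: platanetin has no stereocentre and no stereodefined double bond, so the SMILES describes one achiral compound and no enantiocontrol is needed.

**Step 1**
Reactants: 1 galangin (3,5,7-trihydroxyflavone); 2 prenyl bromide (1-bromo-3-methylbut-2-ene, 1.05 equiv)
Product: 3 galangin 7-O-prenyl ether (3,5-dihydroxy-7-(prenyloxy)flavone)
Conditions: K2CO3 (1.1 equiv), acetone, 45 °C, N2, 6 h
Reagents that add atoms: none
Why: Williamson ether synthesis, in which the 7-OH (para to the C4 carbonyl, the most acidic hydroxyl) is alkylated first while the chelated 5-OH and the less acidic, hydrogen-bonded 3-OH stay free with one equivalent of halide and mild base; no stereocentre is formed.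

**Step 2**
Reactants: 3 galangin 7-O-prenyl ether
Product: 5 flavonol hydroquinone 7-O-prenyl ether (3,5,8-trihydroxy-7-(prenyloxy)flavone), via potassium aryl sulfate 4 (not isolated)
Conditions: K2S2O8 (1.2 equiv), KOH (5 equiv), H2O/pyridine 3:1, 0 to 20 °C, N2, 24 h; bring to pH 6, EtOAc wash (recovers 3); aqueous phase to pH 5 (NaOAc/AcOH), arylsulfatase (Helix pomatia), sodium ascorbate, 37 °C, N2
Reagents that add atoms: potassium peroxydisulfate, [K+].[K+].[O-]S(=O)(=O)OOS(=O)(=O)[O-]
Why: Elbs persulfate oxidation, in which the 5-phenoxide attacks the peroxide oxygen through its para carbon C8 (the site this reaction takes in 5-hydroxy-7-alkoxyflavones), the sulfate ester 4 is protected from over-oxidation and the dianionic oxidant leaves the prenyl alkene alone, followed by enzymatic sulfate ester hydrolysis at pH 5 that frees the 8-OH without the hot mineral acid that would cleave the prenyl ether; no stereocentre is formed.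

**Step 3**
Reactants: 5 flavonol hydroquinone 7-O-prenyl ether
Product: 8 platanetin (3,5,7,8-tetrahydroxy-6-prenylflavone), via prenylpalladium phenoxide ion pair 6 (not isolated), via tert-prenyl ether 7 (not isolated)
Conditions: Pd(PPh3)4 (5 mol %), degassed 1,4-dioxane, 90 °C, N2, dark, 6 h
Reagents that add atoms: none
Why: Proposed new method: zerovalent palladium ionises the O7–CH2 bond of 5 (the 7-oxide is the anion of a vinylogous acid and is hydrogen-bonded by the new 8-OH) to ion pair 6, whose phenoxide recloses on the tertiary allyl terminus (C–O bond formation, the kinetic mode of phenoxides toward π-prenylpalladium) to give tert-prenyl ether 7, and 7 is drained irreversibly by aromatic Claisen [3,3] rearrangement to C6, the only unsubstituted ortho carbon now that C8 carries oxygen, which delivers the prenyl group with normal connectivity; direct attack of C6 on the CH2 terminus of 6 gives the same product, every O-alkylation is reversible under the catalyst while C–C formation is not, the linear ether itself does not undergo Claisen rearrangement at 90 °C, and the free PPh3 keeps the cation bis-ligated against the 3-hydroxy-4-keto chelating site; the closest known chemistry is palladium-catalysed tert-prenylation of phenols with 2-methylbut-3-en-2-yl carbonates followed by Claisen rearrangement, and palladium-catalysed O-to-C allyl migration of 1,3-dicarbonyl enol ethers (Tsuji–Trost type), neither shown for an aryl prenyl ether of a free polyhydroxyflavonol; no stereocentre is formed.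

**Compound list**
1 | galangin (3,5,7-trihydroxy-2-phenyl-4H-chromen-4-one) | O=c1c(O)c(-c2ccccc2)oc2cc(O)cc(O)c12 | starting material
2 | prenyl bromide (1-bromo-3-methylbut-2-ene) | CC(C)=CCBr | starting material
3 | galangin 7-O-prenyl ether (3,5-dihydroxy-7-[(3-methylbut-2-en-1-yl)oxy]-2-phenyl-4H-chromen-4-one) | CC(C)=CCOc1cc(O)c2c(=O)c(O)c(-c3ccccc3)oc2c1 | intermediate
4 | potassium 3,5-dihydroxy-7-[(3-methylbut-2-en-1-yl)oxy]-4-oxo-2-phenyl-4H-chromen-8-yl sulfate | CC(C)=CCOc1cc(O)c2c(=O)c(O)c(-c3ccccc3)oc2c1OS(=O)(=O)[O-].[K+] | intermediate (not isolated)
5 | flavonol hydroquinone 7-O-prenyl ether (3,5,8-trihydroxy-7-[(3-methylbut-2-en-1-yl)oxy]-2-phenyl-4H-chromen-4-one) | CC(C)=CCOc1cc(O)c2c(=O)c(O)c(-c3ccccc3)oc2c1O | intermediate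
6 | ion pair of the (prenyl)bis(triphenylphosphine)palladium cation (allyl drawn σ-bound) and 3,5,8-trihydroxy-4-oxo-2-phenyl-4H-chromen-7-olate | CC(C)=CC[Pd-]([P+](c1ccccc1)(c1ccccc1)c1ccccc1)[P+](c1ccccc1)(c1ccccc1)c1ccccc1.[O-]c1cc(O)c2c(=O)c(O)c(-c3ccccc3)oc2c1O | intermediate (not isolated)
7 | tert-prenyl ether (3,5,8-trihydroxy-7-[(2-methylbut-3-en-2-yl)oxy]-2-phenyl-4H-chromen-4-one) | C=CC(C)(C)Oc1cc(O)c2c(=O)c(O)c(-c3ccccc3)oc2c1O | intermediate (not isolated)
8 | platanetin (3,5,7,8-tetrahydroxy-6-(3-methylbut-2-en-1-yl)-2-phenyl-4H-chromen-4-one) | CC(C)=CCc1c(O)c(O)c2oc(-c3ccccc3)c(O)c(=O)c2c1O | target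

**Totals**
Total step count: 3. Longest linear sequence: 3 steps (from galangin 1).

**Steps most likely to fail**

Step 3 (the proposed new step). The risks are slow ionisation of the trisubstituted allyl ether, loss of the prenyl group as isoprene, and allylation at C2 through the 3-oxide. The fallback uses known chemistry and gives up palladium π-allyl catalysis and the ether-transposition/Claisen relay. It sets out from 5 and comes back at 8 by the solid-acid-promoted direct 1,3-shift of aryl prenyl ethers: activated montmorillonite K10, dry CH2Cl2, 0 to 20 °C, N2. The clay surface ionises the ether and the prenyl group recombines at the ortho carbon; with C8 oxygenated, C6 is the only site. No new compound is made (F0).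

Step 2. The risks are a modest Elbs conversion, oxidative loss of the flavonol, and prenyl ether cleavage if the sulfate hydrolysis is sluggish. The fallback inverts the order so that no acid-labile group is present during oxidation and the classical hydrolysis can be used. It sets out from galangin 1: K2S2O8, aqueous KOH, 0 to 20 °C, N2 gives potassium 3,5,7-trihydroxyflavon-8-yl sulfate F1. This is hydrolysed in the same pot with hot dilute HCl and Na2SO3 to 3,5,7,8-tetrahydroxyflavone F2. F2 is then etherified at its most acidic hydroxyl (O7) with prenyl bromide 2 (1.0 equiv), KHCO3, DMF, 20 °C, N2, which comes back to the route at 5.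

Step 1. The risks are 3,7-di-O-prenylation and some C-prenylation of the phloroglucinol-type ring A. The fallback replaces phenoxide alkylation by a Mitsunobu etherification, which activates the alcohol and reacts only with the most acidic phenol. It sets out from 1 with 3-methylbut-2-en-1-ol, PPh3 and diisopropyl azodicarboxylate in THF, 0 to 20 °C, and comes back at 3. No new compound is made (F0).

**Further compounds**
F0 | step 1 | none | none
F1 | step 2 | potassium 3,5,7-trihydroxy-4-oxo-2-phenyl-4H-chromen-8-yl sulfate | O=c1c(O)c(-c2ccccc2)oc2c(OS(=O)(=O)[O-])c(O)cc(O)c12.[K+]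
F2 | step 2 | 3,5,7,8-tetrahydroxy-2-phenyl-4H-chromen-4-one (8-hydroxygalangin) | O=c1c(O)c(-c2ccccc2)oc2c(O)c(O)cc(O)c12
F0 | step 3 | none | none
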